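You asked for a quick number on Monday's flask, so start from the amounts.

the same everywhere: gas phase 2.5 mM (held); catalyst 0.1 mol%
- Monday's: starting material 10 mM; the very flask that is asked about, followed so far
- Wednesday's: starting material 20 mM; run made earlier
- flask: starting material 10 mM; time 3.0 d

| run | time / h | target / % | crystals / % | starting material / % |
|---|---|---|---|---|
| Monday's | 3.00 | 17 | 0 | 80 |
| Monday's | 6.00 | 32 | 2 | 60 |
| Monday's | 10.0 | 54 | 0 | 36 |
| Monday's | 12.0 | 62 | 3 | 24 |
| Wednesday's | 4.00 | 7 | 0 | 87 |
| Wednesday's | 10.0 | 25 | 4 | 64 |
| Wednesday's | 20.0 | 43 | 12 | 23 |
| Wednesday's | 48.0 | 62 | 31 | 0 |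

(readings scatter by 2 percentage points)

- the target and crystals together standing at 3.0 d, as a percentage of the starting material charged
- concentration of dissolved gas in solution at 3.0 d, in percent of saturation

- amounts and yields of target count crystals too
- given per volume of solution although it is solid: crystals
- at the start none of the gas phase is in solution

The target readings already count crystals, so I never add the two. What remains is the lost share, the gap in the mass balance:

lost share = charge − starting material − target

Monday's run has lost 14.0% at 12.0 h, with 24% of the starting material left. Wednesday's run has lost 34.0% at 20.0 h, with 23% left. So, at nearly equal depth, Wednesday's run, with twice the starting material at the same catalyst loading, shows 2.43 times the lost share of Monday's run. That ratio is the loss factor. This is a reading, and it carries the scatter.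

At its last reading, at 48.0 h, Wednesday's run has lost 38.0%. My reckoning for Monday's flask is:

final lost share = 38.0% / 2.43 = 15.6%

That gives me 84.4% for target and crystals together. Monday's flask used 0.633 mM h⁻¹ on average up to 12.0 h, so at that pace its remaining starting material should last 3.79 h, far less than 3.0 d. I therefore expect dissolved gas back near saturation.

Your forecast says 95% and 99%, and it rests on this: “Wednesday's closes at about 93% by 48 h”. I differ on that point. With crystals inside target, that run closes at 62.0%.

The flask gives 81.3% and >99.9%.

    gas phase ⇌ dissolved gas, rate k1*(csat - [dissolved gas]) (kL = 6.90 × 10⁻⁵ s⁻¹)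
    starting material + dissolved gas + catalyst → catalyst + target (k = 31000 L² mol⁻² s⁻¹)
    starting material + target → side product (k = 0.00120 L mol⁻¹ s⁻¹)
    crystals ⇌ target, rate k4*(cs4 - [target]) while solid is left; crystals form when [target] > cs4 (solubility = 5.40 mM, k = 1.90 × 10⁻⁴ s⁻¹)

The lost share of Monday's flask is 18.7%, which stands as side product, 18.7% at 3.00 d. Now carry the loss factor to the neighbouring flask with 4.0 mM of starting material, loadings held. As a power of the charge, the factor gives the exponent 1.28. Scaling down from Monday's flask:

lost share = 18.7% × (4.0 mM / 10 mM)^1.28 = 5.79%

That neighbouring flask stands at 94.2% target and crystals together, with 5.76% side product at 3.00 d.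

(The data were computed for substances that don't exist, noise included.)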